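Target is the reading to watch, and it counts the idle adduct in.

| setting | gamma | beta | epsilon | summer | midnight | dusk |
|---|---|---|---|---|---|---|
| starting material | 0.80 M | 0.80 M | 0.40 M | 0.80 M | 0.80 M | 0.80 M |
| second substrate | 0.80 M | 0.80 M | 0.80 M | 0.800 M | 0.800 M | 0.800 M |
| free catalyst | 11 mM | 24 mM | 16 mM | 16 mM | 16 mM | 16 mM |
| temperature | 15 °C | 37 °C | 15 °C | 5 °C | 45 °C | 25 °C |
| remark | run made earlier | run made earlier | run made earlier |  |  |  |
| time |  |  |  | 20 min | 20 min | 20 min |

| run | time / min | target / % | starting material / % |
|---|---|---|---|
| gamma | 1.33 | 0.7 | 98.2 |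
| gamma | 2.50 | 2.0 | 95.5 |
| gamma | 6.00 | 5.0 | 91.4 |
| gamma | 15.0 | 12.6 | 80.4 |
| beta | 1.33 | 15.3 | 76.1 |
| beta | 2.50 | 26.9 | 60.3 |
| beta | 4.00 | 40.9 | 46.1 |
| beta | 5.00 | 46.8 | 38.9 |
| epsilon | 4.00 | 6.3 | 90.7 |
| epsilon | 8.00 | 13.4 | 81.6 |
| epsilon | 12.0 | 19.6 | 74.6 |
| epsilon | 15.0 | 23.9 | 68.7 |

(standard deviation of a reading: 0.5 percentage points)

- in percentages every species weighs as the starting material in it: one idle adduct counts as two
- for target the idle adduct is counted in
- steps that have been proposed: catalyst intermediate B -> free catalyst + second product; second substrate + free catalyst <-> catalyst intermediate B; starting material + free catalyst <-> catalyst intermediate A; catalyst intermediate A -> free catalyst + target; starting material + target <-> idle adduct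
- in an amount of target, one idle adduct counts as one target

- the best flask by amount of target, in percent of the starting material charged; "all alike" if 1.5 percentage points covers them all (summer / midnight / dusk / all alike)
- amount of target at the end, in percent of the starting material charged, summer
- amount of target at the end, in percent of the starting material charged, midnight
- amount of target at the end, in percent of the starting material charged, dusk

My reckoning brings each flask down to two times: the 20 min allowed, and the clearing time τ, in which the unreacted share falls by the factor e. From a target reading y at time t, τ = t/(−ln(1 − y)). It takes τ as inverse to the [free catalyst] charged. So the last gamma and beta readings, brought to 16 mM, give: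

τ at 15 °C = 76.6 min

τ at 37 °C = 11.9 min

The two lie 0.809 powers of ten apart, an apparent activation energy of 62.9 kJ/mol. The epsilon run, with half the [starting material], gives 54.9 min, shorter than the gamma figure, so τ is a rough measure. With N = t/τ and target = 1 − exp(−N):

summer: τ = 197 min, N = 0.102, target 9.65%

dusk: τ = 31.7 min, N = 0.631, target 46.8%

midnight: τ = 6.43 min, N = 3.11, target 95.5%

In midnight the time allowed is longer than τ; in summer and dusk it is shorter. So my reckoning puts midnight first.

The forecast, reckoned its own way, gives 9.5% for summer, 48% for dusk and 96% for midnight, and names midnight: “No deactivation is evident, so hottest wins”.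

The flasks give 8.60% in summer, 50.5% in dusk and 90.0% in midnight, so midnight is best, though 6 percentage points under the forecast.

    catalyst intermediate B → free catalyst + second product (k = 110 /min, Ea = 71.0 kJ/mol)
    second substrate + free catalyst ⇌ catalyst intermediate B (K = 0.470 /M, k = 6.10 /M/min, Ea = 63.0 kJ/mol, ΔH = −57.0 kJ/mol)
    starting material + free catalyst ⇌ catalyst intermediate A (K = 20.0 /M, k = 4.00 /M/min, Ea = 45.0 kJ/mol, ΔH = 8.00 kJ/mol)
    catalyst intermediate A → free catalyst + target (k = 4.30 /min, Ea = 87.0 kJ/mol)
    starting material + target ⇌ idle adduct, settled at all times (K = 1.30 /M, ΔH = 6.00 kJ/mol)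
    (constants at 25 °C)

At 20.0 min midnight still holds 4.93% starting material and 10.1% idle adduct, with 0.162% of the second substrate left. The neighbour flask is summer run at 30 °C, with the amounts and time held. There τ = 20.9 min, so:

N = 0.957, target 61.6%

That neighbour flask gives 63.7% target, with 23.3% starting material remaining.

The runs are calculated from invented constants; the scatter is artificial.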